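**Retrosynthetic overview**
1. Ring order: the six-membered carbocycle is bought as the aromatic acylphloroglucinol 1 (para-O-silylated, 2); the dihydrofuran is closed next, and the carbocycle is dearomatised only at the end.
2. Key C–C disconnection: the aryl–CH2 bond between ring and side chain, cut back to 2 and D-malic acid acetonide 3 (activated with 4 as phthalimide ester 5) and made by a light-driven decarboxylative C–H alkylation giving 6.
3. Side chain: the gem-dimethyl carbinol comes from MeMgBr on the dioxolanone of 6, giving diol 7 with the purchased C–O stereocentre intact.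
4. C–O disconnection: the dihydrofuran O–C2 bond, made by Mitsunobu closure of 7 with inversion (8); the silyl group forces closure through the phenol next to the acyl group.
5. Last disconnection: the two prenyl–C5 bonds, made by desilylation (9) and dearomative gem-diprenylation to the target 10.

Assumption: 3 is bought (otherwise one step from D-malic acid with 2,2-dimethoxypropane), and the target, an enolised β-triketone, is obtained as the tautomer set that the given SMILES represents.

**Route**

Step 1
Reactants: 1 2-methyl-1-(2,4,6-trihydroxyphenyl)propan-1-one (phlorisobutyrophenone)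
Product: 2 1-{4-[(tert-butyldimethylsilyl)oxy]-2,6-dihydroxyphenyl}-2-methylpropan-1-one
Conditions: TBSCl (1.05 equiv), imidazole (2.2 equiv), DMF, 0 °C, 2 h
Reagents that add atoms: tert-butyldimethylsilyl chloride (TBSCl), CC(C)(C)[Si](C)(C)Cl
Why: Selective silyl ether formation, because the para hydroxyl is the most acidic one and the only one that is neither hydrogen-bonded to the ketone nor flanked by the acyl group, so one equivalent of TBSCl caps it and leaves the two chelated ortho hydroxyls free; no stereocentre is involved.

Step 2
Reactants: 2 1-{4-[(tert-butyldimethylsilyl)oxy]-2,6-dihydroxyphenyl}-2-methylpropan-1-one; 3 (R)-2-(2,2-dimethyl-5-oxo-1,3-dioxolan-4-yl)acetic acid; 4 N-hydroxyphthalimide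
Product: 6 (5R)-5-({6-[(tert-butyldimethylsilyl)oxy]-2,4-dihydroxy-3-(2-methylpropanoyl)phenyl}methyl)-2,2-dimethyl-1,3-dioxolan-4-one, via phthalimide ester 5 (not isolated)
Conditions: 3, 4, DIC (1.1 equiv), DMA, rt, 3 h; then 2 (2 equiv), K3PO4 (2.2 equiv), degassed, 405 nm LEDs, 20 °C, 16 h
Reagents that add atoms: none
Why: Proposed new method: the potassium phenolate of 2 is an electron-rich donor that absorbs violet light and forms an electron donor–acceptor complex with the electron-poor phthalimide ester 5, so irradiation triggers single-electron transfer, loss of phthalimide anion and CO2, and the resulting primary radical couples with the phenoxyl radical in the solvent cage (or adds to a second phenolate in an SRN1-type chain) at the equivalent C3/C5 positions before tautomerising back to the arene, the stereocentre β to the radical being untouched and staying (R); the closest known reaction types are photochemical donor–acceptor decarboxylative alkylations with N-(acyloxy)phthalimides and the photostimulated SRN1 or phenolate-excitation C-alkylation of phenolates and naphtholates with alkyl iodides, neither shown for an acylphloroglucinol with an unactivated β-oxygenated primary radical.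

Step 3
Reactants: 6 (5R)-5-({6-[(tert-butyldimethylsilyl)oxy]-2,4-dihydroxy-3-(2-methylpropanoyl)phenyl}methyl)-2,2-dimethyl-1,3-dioxolan-4-one
Product: 7 1-{4-[(tert-butyldimethylsilyl)oxy]-3-[(2R)-2,3-dihydroxy-3-methylbutyl]-2,6-dihydroxyphenyl}-2-methylpropan-1-one
Conditions: MeMgBr (7 equiv), THF, −40 to 0 °C; aq. NH4Cl
Reagents that add atoms: methylmagnesium bromide, C[Mg]Br
Why: Double Grignard addition to an activated lactone-type ester gives the tertiary alcohol and frees the secondary hydroxyl with loss of acetone (which consumes part of the excess reagent), while the isopropyl aryl ketone flanked by two magnesium phenoxides is sterically shielded and deactivated as a vinylogous carboxylate; the C–O stereocentre is not touched and stays (R), and any acyl transfer onto the neighbouring phenoxide converges on the same product.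

Step 4
Reactants: 7 1-{4-[(tert-butyldimethylsilyl)oxy]-3-[(2R)-2,3-dihydroxy-3-methylbutyl]-2,6-dihydroxyphenyl}-2-methylpropan-1-one
Product: 8 1-[(2S)-4-[(tert-butyldimethylsilyl)oxy]-6-hydroxy-2-(2-hydroxypropan-2-yl)-2,3-dihydro-1-benzofuran-7-yl]-2-methylpropan-1-one
Conditions: PPh3 (1.5 equiv), DIAD (1.5 equiv), THF, 0 °C to rt
Reagents that add atoms: none
Why: Intramolecular Mitsunobu etherification, in which the secondary alcohol is activated as its oxyphosphonium ion and displaced in a 5-exo-tet SN2 closure by the only phenol within reach (the one next to the acyl group, the para oxygen being silylated), the tertiary alcohol being inert, so the purchased (R) centre is inverted to the (S) centre of the target.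

Step 5
Reactants: 8 1-[(2S)-4-[(tert-butyldimethylsilyl)oxy]-6-hydroxy-2-(2-hydroxypropan-2-yl)-2,3-dihydro-1-benzofuran-7-yl]-2-methylpropan-1-one
Product: 10 Garcinielliptone HD [(2S,7Z)-7-(1-hydroxy-2-methylpropylidene)-2-(2-hydroxypropan-2-yl)-5,5-bis(3-methylbut-2-en-1-yl)-2,3-dihydro-1-benzofuran-4,6(5H,7H)-dione], via desilylated bisphenol 9 (not isolated)
Conditions: KOH (6 equiv), MeOH/H2O, rt, 1 h; then prenyl bromide (2.5 equiv), 0 °C, 3 h; 1 M HCl
Reagents that add atoms: prenyl bromide (1-bromo-3-methylbut-2-ene), CC(C)=CCBr
Why: Hydroxide cleaves the aryl silyl ether, and the carbon flanked by the two phenoxide oxygens, the only unsubstituted and the most nucleophilic ring position, is then C-prenylated twice in the classical hop β-acid type dearomative alkylation of a phloroglucinol, the second alkylation breaking aromaticity to give the enolised triketone; the stereocentre is remote and unaffected.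

**Compound list**
1 | 2-methyl-1-(2,4,6-trihydroxyphenyl)propan-1-one (phlorisobutyrophenone) | CC(C)C(=O)c1c(O)cc(O)cc1O | starting material
2 | 1-{4-[(tert-butyldimethylsilyl)oxy]-2,6-dihydroxyphenyl}-2-methylpropan-1-one | CC(C)C(=O)c1c(O)cc(O[Si](C)(C)C(C)(C)C)cc1O | intermediate
3 | (R)-2-(2,2-dimethyl-5-oxo-1,3-dioxolan-4-yl)acetic acid (D-malic acid acetonide) | OC(=O)C[C@H]1OC(C)(C)OC1=O | starting material
4 | N-hydroxyphthalimide | ON1C(=O)c2ccccc2C1=O | starting material
5 | 1,3-dioxoisoindolin-2-yl 2-[(4R)-2,2-dimethyl-5-oxo-1,3-dioxolan-4-yl]acetate | O=C(C[C@H]1OC(C)(C)OC1=O)ON1C(=O)c2ccccc2C1=O | intermediate (not isolated)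
6 | (5R)-5-({6-[(tert-butyldimethylsilyl)oxy]-2,4-dihydroxy-3-(2-methylpropanoyl)phenyl}methyl)-2,2-dimethyl-1,3-dioxolan-4-one | CC(C)C(=O)c1c(O)cc(O[Si](C)(C)C(C)(C)C)c(C[C@H]2OC(C)(C)OC2=O)c1O | intermediate
7 | 1-{4-[(tert-butyldimethylsilyl)oxy]-3-[(2R)-2,3-dihydroxy-3-methylbutyl]-2,6-dihydroxyphenyl}-2-methylpropan-1-one | CC(C)C(=O)c1c(O)cc(O[Si](C)(C)C(C)(C)C)c(C[C@@H](O)C(C)(C)O)c1O | intermediate
8 | 1-[(2S)-4-[(tert-butyldimethylsilyl)oxy]-6-hydroxy-2-(2-hydroxypropan-2-yl)-2,3-dihydro-1-benzofuran-7-yl]-2-methylpropan-1-one | CC(C)C(=O)c1c(O)cc(O[Si](C)(C)C(C)(C)C)c2C[C@@H](C(C)(C)O)Oc12 | intermediate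
9 | 1-[(2S)-4,6-dihydroxy-2-(2-hydroxypropan-2-yl)-2,3-dihydro-1-benzofuran-7-yl]-2-methylpropan-1-one | CC(C)C(=O)c1c(O)cc(O)c2C[C@@H](C(C)(C)O)Oc12 | intermediate (not isolated)
10 | Garcinielliptone HD | CC(C)=CCC1(CC=C(C)C)C(=O)C2=C(O[C@H](C(C)(C)O)C2)/C(=C(/O)C(C)C)C1=O | target

**Totals**
Total step count: 5. Longest linear sequence: 5 steps (1 → 2 → 6 → 7 → 8 → 10).

**Three steps most likely to fail**

Step 2 (the proposed photochemical alkylation). The risks are thermal O-acylation of the phenolate by 5, attack at the acyl-bearing ring carbon, dialkylation, base-induced loss of the silyl group, and a low quantum yield if the nucleophilic primary radical does not couple efficiently. The fallback uses known chemistry and sets out from 2. Iodination with N-iodosuccinimide (MeCN, 0 °C) gives 1-{4-[(tert-butyldimethylsilyl)oxy]-2,6-dihydroxy-3-iodophenyl}-2-methylpropan-1-one F1. F1 is then joined to 5 (here prepared from 3 and 4 with DIC in CH2Cl2 and isolated) by the known nickel-catalysed reductive decarboxylative cross-electrophile coupling of aryl iodides with N-(acyloxy)phthalimides (NiBr2(dme), 4,4'-di-tert-butyl-2,2'-bipyridine, Zn dust, DMA, rt to 40 °C). This forms the same aryl–CH2 bond at a predefined carbon without using the phenolate as photoreductant, though the doubly ortho-substituted iodide may couple slowly. It comes back to the route at 6.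

Step 4 (Mitsunobu closure of the diol). The risks are attack of the neighbouring tertiary hydroxyl on the activated secondary centre to give an epoxide, which would then open with overall retention and erode the enantiomeric purity, and elimination at the hindered carbinol. The fallback sets out from 6 and closes the ring before the tertiary alcohol exists. Acid methanolysis (MeOH, cat. TsOH, rt) opens the dioxolanone to methyl (2R)-3-{6-[(tert-butyldimethylsilyl)oxy]-2,4-dihydroxy-3-(2-methylpropanoyl)phenyl}-2-hydroxypropanoate F2. Mitsunobu closure at the α-carbon of the ester (PPh3, DIAD, THF), where no second hydroxyl can intervene and SN2 displacement is fast, gives methyl (2S)-4-[(tert-butyldimethylsilyl)oxy]-6-hydroxy-7-(2-methylpropanoyl)-2,3-dihydro-1-benzofuran-2-carboxylate F3 with clean inversion. MeMgBr (THF, −40 to 0 °C) then turns the ester into the tertiary alcohol and returns to the route at 8.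

Step 5 (desilylation and dearomative gem-diprenylation). The risks are O-prenylation, alkylation at the ring-fusion carbon, solvolysis of prenyl bromide and a modest yield, as is usual for this type of alkylation. The fallback sets out from 9, isolated after the hydroxide desilylation by acidification and extraction. Double Tsuji–Trost allylation with the zerovalent palladium complex Pd(PPh3)4 and allyl methyl carbonate (THF, rt) gives (2S,7Z)-7-(1-hydroxy-2-methylpropylidene)-2-(2-hydroxypropan-2-yl)-5,5-di(prop-2-en-1-yl)-2,3-dihydro-1-benzofuran-4,6(5H,7H)-dione F4. Any O-allyl ether is re-ionised by the catalyst, so material funnels to the C,C-diallyl compound. Cross-metathesis of both allyl groups with excess 2-methyl-2-butene (second-generation Grubbs catalyst, RuCl2(=CHPh)(H2IMes)(PCy3), CH2Cl2, 40 °C) installs the two prenyl groups and returns to the route at 10.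

**Further compounds**
F1 | step 2 | 1-{4-[(tert-butyldimethylsilyl)oxy]-2,6-dihydroxy-3-iodophenyl}-2-methylpropan-1-one | CC(C)C(=O)c1c(O)cc(O[Si](C)(C)C(C)(C)C)c(I)c1O
F2 | step 4 | methyl (2R)-3-{6-[(tert-butyldimethylsilyl)oxy]-2,4-dihydroxy-3-(2-methylpropanoyl)phenyl}-2-hydroxypropanoate | COC(=O)[C@H](O)Cc1c(O)c(C(=O)C(C)C)c(O)cc1O[Si](C)(C)C(C)(C)C
F3 | step 4 | methyl (2S)-4-[(tert-butyldimethylsilyl)oxy]-6-hydroxy-7-(2-methylpropanoyl)-2,3-dihydro-1-benzofuran-2-carboxylate | COC(=O)[C@@H]1Cc2c(O[Si](C)(C)C(C)(C)C)cc(O)c(C(=O)C(C)C)c2O1
F4 | step 5 | (2S,7Z)-7-(1-hydroxy-2-methylpropylidene)-2-(2-hydroxypropan-2-yl)-5,5-di(prop-2-en-1-yl)-2,3-dihydro-1-benzofuran-4,6(5H,7H)-dione | C=CCC1(CC=C)C(=O)C2=C(O[C@H](C(C)(C)O)C2)/C(=C(/O)C(C)C)C1=O
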